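**Retrosynthetic overview**

1. Target 25 ⇒ β-keto ester 22. The only ring, the six-membered lactone O–C1–C2–C3–C4–C5 (C1 = lactone carbonyl, chain C6–C20), is closed last by acid lactonisation of the C5 hydroxyl onto a C1 tert-butyl ester. C14–C20 come from oct-1-ene (cross-metathesis at C13=C14, then hydrogenation) and C1–C2 from tert-butyl acetate (aldol on a C3 aldehyde, then oxidation).
2. The C3 aldehyde 16 ⇒ C2-symmetric bis-acetonide 14 by cleaving one of its two homotopic allyl groups. 14 ⇒ diol 13 by acid-driven acetonide migration onto the syn pairs C5/C7 and C9/C11.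
3. 13 ⇒ diol 9 + two allyl acetate: two-directional iridium-catalysed allylation forming C4–C5 and C11–C12 and the C5 and C11 carbinols, with no ring closed.
4. 9 ⇒ propane-1,3-diol 1 + two allyl acetate: the same catalyst forms C6–C7 and C9–C10 and the C7 and C9 carbinols; acetonide formation and ozonolysis with NaBH4 work-up then give 9.
5. Feature on which the plan rests: C5, C7, C9 and C11 are syn, anti, syn, so the C5–C11 tetrol is C2-symmetric about C8. Viewed outward from C8, all four carbinols show allyl-side carbon, H, OH and inner chain in one sense, so one catalyst enantiomer serves both rounds.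

Key step: step 4

Remark on numbering: locants C1–C20 are those of the target throughout. Ring A is the dioxane on O5/O7, ring B the dioxane on O9/O11.

Assumption: the iridium catalyst carrying (S)-BINAP adds allyl to the aldehyde face that gives the (S)-carbinol in the CH2=CH–CH2–CH(OH)–CH2–C(O) array (the (4S,6S)-diol in step 1). If the sense were the opposite, (R)-BINAP would be used in steps 1 and 4 with nothing else changed.

Remark on tautomers: the target is the 4-hydroxy enol form of a 3-oxo-δ-lactone; the lactonisation product is taken to rest as this tautomer.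

**Route**

Step 1
Reactants: 1 propane-1,3-diol; 2 allyl acetate (two equivalents incorporated, used in excess)
Product: 6 (4S,6S)-nona-1,8-diene-4,6-diol, via 3-hydroxypropanal 3 (not isolated), via (3S)-hex-5-ene-1,3-diol 4 (not isolated), via (3S)-3-hydroxyhex-5-enal 5 (not isolated)
Conditions: [Ir(cod)Cl]2 (5 mol%), (S)-BINAP (10 mol%), 4-chloro-3-nitrobenzoic acid (20 mol%), Cs2CO3 (40 mol%), 1,4-dioxane, 90 °C
Reagents that add atoms: none
Why: Iridium-catalysed transfer-hydrogenative C-allylation run in two directions: each CH2OH terminus is dehydrogenated in turn (3, then 5 after the first addition) and the transient aldehyde is captured by the (S)-BINAP-bound allyliridium through a closed chair transition state, so the catalyst should set C7 and C9 with the same sense to give the C2-symmetric anti diol, the minor facial pathway ending mainly in the separable meso diol.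

Step 2
Reactants: 6 (4S,6S)-nona-1,8-diene-4,6-diol
Product: 7 (4S,6S)-2,2-dimethyl-4,6-di(prop-2-en-1-yl)-1,3-dioxane
Conditions: 2,2-dimethoxypropane, PPTS (5 mol%), CH2Cl2, rt
Reagents that add atoms: 2,2-dimethoxypropane COC(C)(C)OC
Why: Acid-catalysed transketalisation of the anti 1,3-diol with 2,2-dimethoxypropane (acetonide formation) should give the trans-4,6-disubstituted 1,3-dioxane without touching either stereocentre or the terminal alkenes.

Step 3
Reactants: 7 (4S,6S)-2,2-dimethyl-4,6-di(prop-2-en-1-yl)-1,3-dioxane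
Product: 9 2,2'-[(4S,6S)-2,2-dimethyl-1,3-dioxane-4,6-diyl]diethanol, via bis-ozonide 8 (not isolated)
Conditions: O3, CH2Cl2, −78 °C; then NaBH4, MeOH, −78 °C → rt
Reagents that add atoms: ozone [O-][O+]=O
Why: Criegee ozonolysis of both terminal alkenes in a non-participating solvent gives bis-ozonide 8, which NaBH4 reduces in the same flask to the two primary alcohols, so that no β-alkoxy aldehyde is isolated and the acetonide and the C7 and C9 centres are untouched.

Step 4
Reactants: 9 2,2'-[(4S,6S)-2,2-dimethyl-1,3-dioxane-4,6-diyl]diethanol; 2 allyl acetate (two equivalents incorporated, used in excess)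
Product: 13 (2S,2'S)-1,1'-[(4S,6S)-2,2-dimethyl-1,3-dioxane-4,6-diyl]bis(pent-4-en-2-ol), via hydroxy aldehyde 10 (not isolated), via mono-allyl diol 11 (not isolated), via mono-allyl aldehyde 12 (not isolated)
Conditions: [Ir(cod)Cl]2 (5 mol%), (S)-BINAP (10 mol%), 4-chloro-3-nitrobenzoic acid (20 mol%), Cs2CO3 (40 mol%), 1,4-dioxane, 90 °C, sealed vessel
Reagents that add atoms: none
Why: [Ir(cod)Cl]2, (S)-BINAP, allyl acetate and 4-chloro-3-nitrobenzoic acid assemble in situ into a cyclometallated π-allyl C,O-benzoate complex of trivalent iridium, which binds a primary alkoxide of 9, dehydrogenates it by β-hydride elimination to the transient aldehyde 10, is deprotonated at the hydride to monovalent iridium, adds allyl acetate oxidatively and delivers the allyl group to the aldehyde through a closed six-membered chair transition state, the sequence then repeating at the second terminus by way of 11 and 12. The closest known reaction type is the iridium-catalysed transfer-hydrogenative allylation of primary alcohols in its two-directional form on 1,3-diols and their acetonide-bridged homologues, so the step stays within known chemistry for this substrate class. No ring is closed: the C4–C5 and C11–C12 bonds and the C5 and C11 carbinols are formed while the 1,3-dioxane is a spectator. Both new stereocentres are set by the catalyst (the (S)-BINAP ligand and the stereogenic metal centre of the cyclometallated complex), which should select the same aldehyde face as in step 1 because, seen from C8, C5 and C11 present allyl carbon, hydrogen, hydroxyl and inner chain in the same sense as C7 and C9. The step needs facial selectivity that overrides the resident C7 and C9 centres, which is expected because they sit β to the transient carbonyl and exert only weak 1,3-induction in a closed transition state, and it needs chemoselectivity for the primary termini, which the much slower dehydrogenation of the secondary homoallylic alcohols provides. The acetonide should survive because the medium is buffered by Cs2CO3 and the acetic acid set free is a weak acid in dioxane.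

Step 5
Reactants: 13 (2S,2'S)-1,1'-[(4S,6S)-2,2-dimethyl-1,3-dioxane-4,6-diyl]bis(pent-4-en-2-ol)
Product: 14 bis[(4S,6S)-2,2-dimethyl-6-(prop-2-en-1-yl)-1,3-dioxan-4-yl]methane
Conditions: 2,2-dimethoxypropane (5 equiv), camphorsulfonic acid (10 mol%), acetone, rt
Reagents that add atoms: 2,2-dimethoxypropane COC(C)(C)OC
Why: Acid-catalysed acetonide equilibration (thermodynamic transketalisation): the trans-4,6-disubstituted dioxane on the anti C7/C9 pair must adopt a twist-boat, whereas the syn pairs C5/C7 and C9/C11 give chair dioxanes with both substituents equatorial, so under reversible conditions with excess 2,2-dimethoxypropane the C2-symmetric bis-acetonide should be the sink, with no stereocentre touched.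

Step 6
Reactants: 14 bis[(4S,6S)-2,2-dimethyl-6-(prop-2-en-1-yl)-1,3-dioxan-4-yl]methane
Product: 15 3-[(4S,6S)-6-{[(4S,6S)-2,2-dimethyl-6-(prop-2-en-1-yl)-1,3-dioxan-4-yl]methyl}-2,2-dimethyl-1,3-dioxan-4-yl]propane-1,2-diol (both epimers at the new carbinol)
Conditions: OsO4 (2 mol%), N-methylmorpholine N-oxide (0.7 equiv), acetone/H2O, 0 °C → rt; unreacted 14 recovered
Reagents that add atoms: N-methylmorpholine N-oxide C[N+]1([O-])CCOCC1; water O (both oxygen atoms are delivered through catalytic OsO4 O=[Os](=O)(=O)=O)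
Why: Upjohn dihydroxylation with the oxidant as limiting reagent: the two allyl groups of C2-symmetric 14 are homotopic, so mono-oxidation gives one constitution only (the new C3 carbinol forms as both epimers and is cleaved off in step 7), the distribution between 14, 15 and doubly oxidised material is statistical, and recovered 14 is recycled.

Step 7
Reactants: 15 (mono-diol)
Product: 16 2-[(4R,6R)-6-{[(4S,6S)-2,2-dimethyl-6-(prop-2-en-1-yl)-1,3-dioxan-4-yl]methyl}-2,2-dimethyl-1,3-dioxan-4-yl]acetaldehyde
Conditions: NaIO4, THF/H2O, 0 °C → rt; used at once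
Reagents that add atoms: none
Why: Malaprade glycol cleavage by periodate in neutral aqueous THF should give the C3 aldehyde and formaldehyde without opening the acetonides, and the aldehyde is taken on directly because β-elimination of the C5 oxygen is its main liability.

Step 8
Reactants: 16 (C3 aldehyde); 17 tert-butyl acetate
Product: 18 tert-butyl 4-[(4S,6S)-6-{[(4S,6S)-2,2-dimethyl-6-(prop-2-en-1-yl)-1,3-dioxan-4-yl]methyl}-2,2-dimethyl-1,3-dioxan-4-yl]-3-hydroxybutanoate (both C3 epimers)
Conditions: LiN(iPr)2, tert-butyl acetate, THF, −78 °C; then 16, −78 °C; NH4Cl aq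
Reagents that add atoms: none
Why: Acetate aldol addition of the preformed lithium enolate of tert-butyl acetate to the aldehyde at −78 °C adds C1 and C2, the low temperature suppressing β-elimination, and the C3 carbinol is formed as both epimers, which does not matter because it is oxidised in step 9.

Step 9
Reactants: 18 (β-hydroxy ester)
Product: 19 tert-butyl 4-[(4R,6R)-6-{[(4S,6S)-2,2-dimethyl-6-(prop-2-en-1-yl)-1,3-dioxan-4-yl]methyl}-2,2-dimethyl-1,3-dioxan-4-yl]-3-oxobutanoate
Conditions: Dess–Martin periodinane (1.2 equiv), pyridine, CH2Cl2, 0 °C → rt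
Reagents that add atoms: none
Why: Dess–Martin oxidation buffered with pyridine converts the C3 carbinol into the ketone under mild conditions that should leave the acetonides, the terminal alkene and the enolisable β-keto ester intact.

Step 10
Reactants: 19 (β-keto ester); 20 oct-1-ene
Product: 21 tert-butyl 4-[(4R,6R)-6-{[(4S,6S)-2,2-dimethyl-6-(non-2-en-1-yl)-1,3-dioxan-4-yl]methyl}-2,2-dimethyl-1,3-dioxan-4-yl]-3-oxobutanoate (E/Z mixture)
Conditions: oct-1-ene (5 equiv), second-generation Grubbs catalyst (H2IMes)(PCy3)Cl2Ru=CHPh (5 mol%), CH2Cl2, 40 °C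
Reagents that add atoms: none
Why: Olefin cross-metathesis of the terminal alkene of 19 with an excess of oct-1-ene should form the C13=C14 bond with loss of ethene, the ruthenium carbene tolerating the β-keto ester and the acetonides, and the expected E/Z mixture is of no consequence because step 11 saturates the alkene.

Step 11
Reactants: 21 (cross-metathesis product)
Product: 22 tert-butyl 4-[(4R,6R)-6-{[(4S,6S)-2,2-dimethyl-6-nonyl-1,3-dioxan-4-yl]methyl}-2,2-dimethyl-1,3-dioxan-4-yl]-3-oxobutanoate
Conditions: H2 (1 atm), Pd/C (10 wt%), EtOAc, rt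
Reagents that add atoms: none
Why: Heterogeneous catalytic hydrogenation over Pd/C saturates the isolated disubstituted alkene, while the ketone, the tert-butyl ester and the acetonides are inert under these neutral conditions.

Step 12
Reactants: 22 (saturated β-keto ester bis-acetonide)
Product: 25 (6R)-4-hydroxy-6-[(2R,4S,6S)-2,4,6-trihydroxypentadecyl]-5,6-dihydro-2H-pyran-2-one, via tetrol ester 23 (not isolated), via tetrol acid 24 (not isolated)
Conditions: TFA/CH2Cl2/H2O (10:10:1), 0 °C → rt; evaporation, reversed-phase chromatography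
Reagents that add atoms: none
Why: Aqueous acid hydrolyses both acetonides to tetrol ester 23, acidolysis of the tert-butyl ester then gives acid 24, and acid-catalysed lactonisation of the C5 hydroxyl onto C1 (6-exo-trig) closes the only ring, the 3-oxo lactone resting as its conjugated 4-hydroxy enol, with no bond to C5, C7, C9 or C11 being broken.

**Compound list**

1 | propane-1,3-diol | OCCCO | starting material
2 | allyl acetate (prop-2-en-1-yl acetate) | C=CCOC(C)=O | starting material
3 | 3-hydroxypropanal (not isolated, step 1) | O=CCCO | intermediate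
4 | (3S)-hex-5-ene-1,3-diol (not isolated, step 1) | C=CC[C@H](O)CCO | intermediate
5 | (3S)-3-hydroxyhex-5-enal (not isolated, step 1) | C=CC[C@H](O)CC=O | intermediate
6 | (4S,6S)-nona-1,8-diene-4,6-diol | C=CC[C@H](O)C[C@@H](O)CC=C | intermediate
7 | (4S,6S)-2,2-dimethyl-4,6-di(prop-2-en-1-yl)-1,3-dioxane | C=CC[C@H]1C[C@H](CC=C)OC(C)(C)O1 | intermediate
8 | (4R,6R)-2,2-dimethyl-4,6-bis[(1,2,4-trioxolan-3-yl)methyl]-1,3-dioxane (bis-ozonide, ozonide carbons unassigned; not isolated, step 3) | C1OC(C[C@H]2C[C@H](CC3OCOO3)OC(C)(C)O2)OO1 | intermediate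
9 | 2,2'-[(4S,6S)-2,2-dimethyl-1,3-dioxane-4,6-diyl]diethanol (C5–C11; key-step precursor) | OCC[C@H]1C[C@H](CCO)OC(C)(C)O1 | intermediate
10 | 2-[(4R,6S)-6-(2-hydroxyethyl)-2,2-dimethyl-1,3-dioxan-4-yl]acetaldehyde (hydroxy aldehyde; not isolated, step 4) | O=CC[C@H]1C[C@H](CCO)OC(C)(C)O1 | intermediate
11 | (2S)-1-[(4S,6S)-6-(2-hydroxyethyl)-2,2-dimethyl-1,3-dioxan-4-yl]pent-4-en-2-ol (mono-allyl diol; not isolated, step 4) | C=CC[C@H](O)C[C@H]1C[C@H](CCO)OC(C)(C)O1 | intermediate
12 | 2-{(4R,6S)-6-[(2S)-2-hydroxypent-4-en-1-yl]-2,2-dimethyl-1,3-dioxan-4-yl}acetaldehyde (mono-allyl aldehyde; not isolated, step 4) | C=CC[C@H](O)C[C@H]1C[C@H](CC=O)OC(C)(C)O1 | intermediate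
13 | (2S,2'S)-1,1'-[(4S,6S)-2,2-dimethyl-1,3-dioxane-4,6-diyl]bis(pent-4-en-2-ol) (key-step product; C5, C7, C9, C11 set) | C=CC[C@H](O)C[C@H]1C[C@H](C[C@@H](O)CC=C)OC(C)(C)O1 | intermediate
14 | bis[(4S,6S)-2,2-dimethyl-6-(prop-2-en-1-yl)-1,3-dioxan-4-yl]methane (C2-symmetric; both dioxanes cis-4,6-disubstituted) | C=CC[C@H]1C[C@@H](C[C@@H]2C[C@H](CC=C)OC(C)(C)O2)OC(C)(C)O1 | intermediate
15 | 3-[(4S,6S)-6-{[(4S,6S)-2,2-dimethyl-6-(prop-2-en-1-yl)-1,3-dioxan-4-yl]methyl}-2,2-dimethyl-1,3-dioxan-4-yl]propane-1,2-diol (both epimers at the secondary carbinol) | OCC(O)C[C@H]1C[C@@H](C[C@@H]2C[C@H](CC=C)OC(C)(C)O2)OC(C)(C)O1 | intermediate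
16 | 2-[(4R,6R)-6-{[(4S,6S)-2,2-dimethyl-6-(prop-2-en-1-yl)-1,3-dioxan-4-yl]methyl}-2,2-dimethyl-1,3-dioxan-4-yl]acetaldehyde | O=CC[C@H]1C[C@@H](C[C@@H]2C[C@H](CC=C)OC(C)(C)O2)OC(C)(C)O1 | intermediate
17 | tert-butyl acetate | CC(=O)OC(C)(C)C | starting material
18 | tert-butyl 4-[(4S,6S)-6-{[(4S,6S)-2,2-dimethyl-6-(prop-2-en-1-yl)-1,3-dioxan-4-yl]methyl}-2,2-dimethyl-1,3-dioxan-4-yl]-3-hydroxybutanoate (both C3 epimers) | CC(C)(C)OC(=O)CC(O)C[C@H]1C[C@@H](C[C@@H]2C[C@H](CC=C)OC(C)(C)O2)OC(C)(C)O1 | intermediate
19 | tert-butyl 4-[(4R,6R)-6-{[(4S,6S)-2,2-dimethyl-6-(prop-2-en-1-yl)-1,3-dioxan-4-yl]methyl}-2,2-dimethyl-1,3-dioxan-4-yl]-3-oxobutanoate | CC(C)(C)OC(=O)CC(=O)C[C@H]1C[C@@H](C[C@@H]2C[C@H](CC=C)OC(C)(C)O2)OC(C)(C)O1 | intermediate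
20 | oct-1-ene | C=CCCCCCC | starting material
21 | tert-butyl 4-[(4R,6R)-6-{[(4S,6S)-2,2-dimethyl-6-(non-2-en-1-yl)-1,3-dioxan-4-yl]methyl}-2,2-dimethyl-1,3-dioxan-4-yl]-3-oxobutanoate (E/Z mixture) | CC(C)(C)OC(=O)CC(=O)C[C@H]1C[C@@H](C[C@@H]2C[C@H](CC=CCCCCCC)OC(C)(C)O2)OC(C)(C)O1 | intermediate
22 | tert-butyl 4-[(4R,6R)-6-{[(4S,6S)-2,2-dimethyl-6-nonyl-1,3-dioxan-4-yl]methyl}-2,2-dimethyl-1,3-dioxan-4-yl]-3-oxobutanoate | CC(C)(C)OC(=O)CC(=O)C[C@H]1C[C@@H](C[C@@H]2C[C@H](CCCCCCCCC)OC(C)(C)O2)OC(C)(C)O1 | intermediate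
23 | tert-butyl (5R,7R,9S,11S)-5,7,9,11-tetrahydroxy-3-oxoicosanoate (tetrol ester; not isolated, step 12) | CC(C)(C)OC(=O)CC(=O)C[C@H](O)C[C@H](O)C[C@@H](O)C[C@@H](O)CCCCCCCCC | intermediate
24 | (5R,7R,9S,11S)-5,7,9,11-tetrahydroxy-3-oxoicosanoic acid (tetrol acid; not isolated, step 12) | OC(=O)CC(=O)C[C@H](O)C[C@H](O)C[C@@H](O)C[C@@H](O)CCCCCCCCC | intermediate
25 | (6R)-4-hydroxy-6-[(2R,4S,6S)-2,4,6-trihydroxypentadecyl]-5,6-dihydro-2H-pyran-2-one (CNP0075663.1) | CCCCCCCCC[C@H](O)C[C@H](O)C[C@@H](O)C[C@@H]1CC(O)=CC(=O)O1 | target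

**Step count and risks**

Total step count: 12. Longest linear sequence: 12 steps (1 to 25); the route is fully linear.

Steps most likely to fail:

1. Step 4 (key step). The second allylation may stall at mono-adduct 11, catalyst control may be eroded at one terminus so that a C5 or C11 epimer accumulates, or the acetonide may shift or be lost during prolonged heating as acetic acid builds up. Fallback: setting out from 9, a Swern oxidation ((COCl)2, DMSO, Et3N, CH2Cl2, −78 °C) would give 2,2'-[(4R,6R)-2,2-dimethyl-1,3-dioxane-4,6-diyl]diacetaldehyde F1, used crude and cold. Both termini would then be allylated under stoichiometric reagent control by Brown allylation with (−)-Ipc2B(allyl), the enantiomer made from (+)-α-pinene that converts acetaldehyde into (R)-pent-4-en-2-ol (Et2O, −78 °C; NaOH/H2O2 work-up). The fallback comes back to the route at 13.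

2. Step 6. The second alkene is dihydroxylated at the same rate as the first, so the outcome rests on stopping at partial conversion, and doubly oxidised material is lost. Fallback: setting out from 14, exhaustive ozonolysis (O3, CH2Cl2, −78 °C; then PPh3) removes the selectivity question at the oxidation stage. It would give, through bis{(4R,6R)-2,2-dimethyl-6-[(1,2,4-trioxolan-3-yl)methyl]-1,3-dioxan-4-yl}methane F2 (not isolated), the C2-symmetric dialdehyde bis[(4R,6R)-2,2-dimethyl-6-(2-oxoethyl)-1,3-dioxan-4-yl]methane F3. Slow addition of a deficit of the ylide from heptyltriphenylphosphonium bromide and NaN(SiMe3)2 (THF, −78 °C) to F3 would give the mono-olefin 2-[(4R,6R)-6-({(4S,6S)-2,2-dimethyl-6-[(2Z)-non-2-en-1-yl]-1,3-dioxan-4-yl}methyl)-2,2-dimethyl-1,3-dioxan-4-yl]acetaldehyde F4, with F3 recovered. The conditions of step 8 would then give tert-butyl 4-[(4S,6S)-6-({(4S,6S)-2,2-dimethyl-6-[(2Z)-non-2-en-1-yl]-1,3-dioxan-4-yl}methyl)-2,2-dimethyl-1,3-dioxan-4-yl]-3-hydroxybutanoate F5, and the conditions of step 9 the (Z) isomer of 21, where the fallback comes back to the route. Steps 7 to 10 are bypassed and oct-1-ene 20 is no longer needed.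

3. Step 12. After acetonide loss the C7 hydroxyl can add to the C3 ketone and the hemiketal can dehydrate to a cyclic enol ether; the free β-keto acid can decarboxylate before it lactonises; hydroxyls can be trifluoroacetylated. Fallback: setting out from 22, 80% aqueous AcOH at 40 °C would remove only the acetonides, and 23 would be isolated. Heated in dilute toluene at 110 °C, 23 should lose tert-butanol to give the acylketene (5R,7R,9S,11S)-5,7,9,11-tetrahydroxy-3-oxoicos-1-en-1-one F6 (not isolated), which the C5 hydroxyl traps through a six-membered transition state. The fallback comes back to the route at 25 under neutral conditions, with no free β-keto acid and no strong acid involved.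

Further compounds
F1 | step 4 | 2,2'-[(4R,6R)-2,2-dimethyl-1,3-dioxane-4,6-diyl]diacetaldehyde | O=CC[C@H]1C[C@H](CC=O)OC(C)(C)O1
F2 | step 6 | bis{(4R,6R)-2,2-dimethyl-6-[(1,2,4-trioxolan-3-yl)methyl]-1,3-dioxan-4-yl}methane (bis-ozonide, ozonide carbons unassigned, not isolated) | C1OC(C[C@H]2C[C@@H](C[C@@H]3C[C@H](CC4OCOO4)OC(C)(C)O3)OC(C)(C)O2)OO1
F3 | step 6 | bis[(4R,6R)-2,2-dimethyl-6-(2-oxoethyl)-1,3-dioxan-4-yl]methane | O=CC[C@H]1C[C@@H](C[C@@H]2C[C@H](CC=O)OC(C)(C)O2)OC(C)(C)O1
F4 | step 6 | 2-[(4R,6R)-6-({(4S,6S)-2,2-dimethyl-6-[(2Z)-non-2-en-1-yl]-1,3-dioxan-4-yl}methyl)-2,2-dimethyl-1,3-dioxan-4-yl]acetaldehyde | O=CC[C@H]1C[C@@H](C[C@@H]2C[C@H](C/C=C\CCCCCC)OC(C)(C)O2)OC(C)(C)O1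
F5 | step 6 | tert-butyl 4-[(4S,6S)-6-({(4S,6S)-2,2-dimethyl-6-[(2Z)-non-2-en-1-yl]-1,3-dioxan-4-yl}methyl)-2,2-dimethyl-1,3-dioxan-4-yl]-3-hydroxybutanoate (both C3 epimers) | CC(C)(C)OC(=O)CC(O)C[C@H]1C[C@@H](C[C@@H]2C[C@H](C/C=C\CCCCCC)OC(C)(C)O2)OC(C)(C)O1
F6 | step 12 | (5R,7R,9S,11S)-5,7,9,11-tetrahydroxy-3-oxoicos-1-en-1-one (acylketene, not isolated) | O=C=CC(=O)C[C@H](O)C[C@H](O)C[C@@H](O)C[C@@H](O)CCCCCCCCC
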